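**Strategy.** The route rests on cutting the bond between the carbinol carbon C1′ (the carbon on C4 of the furan-2(5H)-one ring) and the allylic methylene C2′. C1′–OH, C2′, the C3′=C4′ alkene and the CH2OH carbon on C4′ form the pattern of a vinylogous aldol adduct once CH2OH is read as an ester. A catalytic asymmetric vinylogous Mukaiyama aldol reaction therefore joins a C20 silyl dienol ether, made from an α-homofarnesyl crotonate, to furan-3-carbaldehyde, the furanone ring in masked form. In one operation it forms C1′–C2′, sets the (R)-carbinol and fixes the E geometry of C3′=C4′. Ester reduction and furan-to-butenolide oxidation then complete the target.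

Key step: step 5

Remark (assumption): the (R,R)-bisphosphoramide/SiCl4 catalyst is taken to direct the dienol ether to the Re face of furan-3-carbaldehyde, as with other aromatic aldehydes (the (S,S)-catalyst would be used if the sense were opposite); the ketene acetal geometry of 8 is not relayed to the product and is left undefined, and either geometric isomer of bromoester 5 converges on the same 8.

**Step 1**
Reactants: 1 (2E,6E)-farnesol
Product: 2 (2E,6E)-farnesal
Conditions: TEMPO (10 mol%), PhI(OAc)2 (1.1 equiv), CH2Cl2, 0 °C to rt
Reagents that add atoms: none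
Why: Oxoammonium (TEMPO/PhI(OAc)2) oxidation should take the primary allylic alcohol to the enal under near-neutral conditions that neither isomerise the 2E alkene nor touch the remote trisubstituted alkenes.

**Step 2**
Reactants: 2 (2E,6E)-farnesal
Product: 3 (3E,7E)-4,8,12-trimethyltrideca-1,3,7,11-tetraene
Conditions: Ph3PCH3Br, n-BuLi, THF, 0 °C; then 2, 0 °C to rt
Reagents that add atoms: methyltriphenylphosphonium bromide, C[P+](c1ccccc1)(c1ccccc1)c1ccccc1.[Br-]
Why: Wittig methylenation of the enal with the non-stabilised ylide should give the terminal 1,3-diene and leave the existing alkene geometries unchanged.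

**Step 3**
Reactants: 3 (3E,7E)-4,8,12-trimethyltrideca-1,3,7,11-tetraene; 4 9-borabicyclo[3.3.1]nonane (9-BBN); 5 methyl (Z)-2-bromobut-2-enoate
Product: 7 methyl (2E)-2-[(3E,7E)-4,8,12-trimethyltrideca-3,7,11-trien-1-yl]but-2-enoate, via B-homofarnesyl-9-BBN 6 (not isolated)
Conditions: 4 (1.05 equiv), THF, 0 °C to rt; then 5, PdCl2(dppf) (5 mol%), AsPh3 (5 mol%), Cs2CO3, DMF/H2O, rt
Reagents that add atoms: none
Why: 9-BBN should add anti-Markovnikov to the only monosubstituted alkene (the diene terminus) much faster than to the trisubstituted alkenes, and the primary alkylborane should then couple with the α-bromoenoate with retention of alkene geometry (hydroboration followed by B-alkyl Suzuki–Miyaura cross-coupling).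

**Step 4**
Reactants: 7 methyl (2E)-2-[(3E,7E)-4,8,12-trimethyltrideca-3,7,11-trien-1-yl]but-2-enoate
Product: 8 tert-butyl({1-methoxy-2-[(3E,7E)-4,8,12-trimethyltrideca-3,7,11-trien-1-yl]buta-1,3-dien-1-yl}oxy)dimethylsilane
Conditions: LDA (1.2 equiv), THF/DMPU, −78 °C; TBSCl, −78 °C to 0 °C; pentane, cold pH 7 buffer wash (removes DMPU completely)
Reagents that add atoms: tert-butyldimethylsilyl chloride, CC(C)(C)[Si](C)(C)Cl
Why: In the presence of DMPU, LDA should remove a proton from the γ-methyl group (the only acidic site) instead of adding in a conjugate sense, and O-silylation of the lithium dienolate should give the vinylketene silyl acetal (kinetic γ-deprotonation and silyl ketene acetal formation).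

**Step 5**
Reactants: 8 tert-butyl({1-methoxy-2-[(3E,7E)-4,8,12-trimethyltrideca-3,7,11-trien-1-yl]buta-1,3-dien-1-yl}oxy)dimethylsilane; 9 furan-3-carbaldehyde
Product: 10 methyl (2E,5R)-5-(furan-3-yl)-5-hydroxy-2-[(3E,7E)-4,8,12-trimethyltrideca-3,7,11-trien-1-yl]pent-2-enoate
Conditions: SiCl4 (1.2 equiv), (R,R)-binaphthyldiamine-derived bisphosphoramide (5 mol%), i-Pr2NEt (10 mol%), CH2Cl2, −78 °C; aq. KF/NaHCO3
Reagents that add atoms: none
Why: The chiral bisphosphoramide should bind SiCl4 and ionise it to a cationic trichlorosilyl Lewis acid that activates the aldehyde of 9; the terminal (γ) CH2 of dienol ether 8 then attacks through an open transition state, chloride removes the TBS group, and the adduct is released as its trichlorosilyl ether, which is hydrolysed on work-up. The closest known reaction type is the Lewis-base-catalysed, SiCl4-mediated enantioselective vinylogous Mukaiyama aldol addition of ester-derived silyl dienol ethers (α-alkyl examples included) to aromatic and heteroaromatic aldehydes. No ring is closed. The new stereocentre is controlled by the catalyst alone: the (R,R)-ligand should shield the Si face of the bound aldehyde, so that attack on the Re face gives the (R)-carbinol. The step needs γ- over α-attack, which the fully substituted and shielded α-carbon secures, and the E-enoate (ester trans to the new CH2, chain cis to it), which reaction through the s-trans conformer of the diene secures because the s-cis conformer suffers a clash between the vinyl terminus and the OMe/OTBS end. Furan ring and trisubstituted alkenes should not compete for the silicon Lewis acid at −78 °C, and the catalytic amine removes adventitious HCl that could trigger polyene cyclisation.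

**Step 6**
Reactants: 10 methyl (2E,5R)-5-(furan-3-yl)-5-hydroxy-2-[(3E,7E)-4,8,12-trimethyltrideca-3,7,11-trien-1-yl]pent-2-enoate
Product: 11 (1R,3E,7E,11E)-1-(furan-3-yl)-4-(hydroxymethyl)-8,12,16-trimethylheptadeca-3,7,11,15-tetraen-1-ol
Conditions: DIBAL-H (3.5 equiv), CH2Cl2, −78 °C to −20 °C; aq. Rochelle salt
Reagents that add atoms: none
Why: DIBAL-H should reduce the conjugated methyl ester to the primary allylic alcohol by 1,2-hydride delivery, with the free carbinol consuming one equivalent as its aluminium alkoxide and the furan, alkenes and stereocentre left untouched.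

**Step 7**
Reactants: 11 (1R,3E,7E,11E)-1-(furan-3-yl)-4-(hydroxymethyl)-8,12,16-trimethylheptadeca-3,7,11,15-tetraen-1-ol
Product: 13 hippolide C 4-[(1R,3E,7E,11E)-1-hydroxy-4-(hydroxymethyl)-8,12,16-trimethylheptadeca-3,7,11,15-tetraen-1-yl]furan-2(5H)-one, via γ-hydroxybutenolide 12 (not isolated)
Conditions: O2, hν (visible), Rose Bengal (cat.), i-Pr2NEt, CH2Cl2/MeOH, −78 °C, stopped at full conversion; Ar purge; NaBH4, −78 °C to 0 °C; 1 M HCl to pH 3
Reagents that add atoms: dioxygen (as singlet oxygen), O=O
Why: Singlet oxygen should add [4+2] to the furan faster than it undergoes ene reactions with the trisubstituted alkenes at −78 °C, the hindered base should remove the endoperoxide bridgehead proton remote from the side chain so that the hemiacetal carbon ends up next to the substituted ring carbon, and borohydride reduction of the ring-opened formyl carboxylate followed by acid-induced lactonisation should give the 4-substituted furan-2(5H)-one with the carbinol stereocentre untouched (base-directed furan photooxygenation, then hydroxybutenolide reduction).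

**Compound list**
1 | (2E,6E)-farnesol | CC(C)=CCC/C(C)=C/CC/C(C)=C/CO | starting material
2 | (2E,6E)-farnesal | CC(C)=CCC/C(C)=C/CC/C(C)=C/C=O | intermediate
3 | (3E,7E)-4,8,12-trimethyltrideca-1,3,7,11-tetraene | CC(C)=CCC/C(C)=C/CC/C(C)=C/C=C | intermediate
4 | 9-borabicyclo[3.3.1]nonane (9-BBN) | B1C2CCCC1CCC2 | starting material
5 | methyl (Z)-2-bromobut-2-enoate | C/C=C(\Br)C(=O)OC | starting material
6 | 9-[(3E,7E)-4,8,12-trimethyltrideca-3,7,11-trien-1-yl]-9-borabicyclo[3.3.1]nonane (B-homofarnesyl-9-BBN) | CC(C)=CCC/C(C)=C/CC/C(C)=C/CCB1C2CCCC1CCC2 | intermediate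
7 | methyl (2E)-2-[(3E,7E)-4,8,12-trimethyltrideca-3,7,11-trien-1-yl]but-2-enoate | CC(C)=CCC/C(C)=C/CC/C(C)=C/CC/C(=C\C)C(=O)OC | intermediate
8 | tert-butyl({1-methoxy-2-[(3E,7E)-4,8,12-trimethyltrideca-3,7,11-trien-1-yl]buta-1,3-dien-1-yl}oxy)dimethylsilane (ketene acetal geometry undefined) | CC(C)=CCC/C(C)=C/CC/C(C)=C/CCC(C=C)=C(OC)O[Si](C)(C)C(C)(C)C | intermediate
9 | furan-3-carbaldehyde | O=Cc1ccoc1 | starting material
10 | methyl (2E,5R)-5-(furan-3-yl)-5-hydroxy-2-[(3E,7E)-4,8,12-trimethyltrideca-3,7,11-trien-1-yl]pent-2-enoate | CC(C)=CCC/C(C)=C/CC/C(C)=C/CC/C(=C\C[C@@H](O)c1ccoc1)C(=O)OC | intermediate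
11 | (1R,3E,7E,11E)-1-(furan-3-yl)-4-(hydroxymethyl)-8,12,16-trimethylheptadeca-3,7,11,15-tetraen-1-ol | CC(C)=CCC/C(C)=C/CC/C(C)=C/CC/C(=C\C[C@@H](O)c1ccoc1)CO | intermediate
12 | 5-hydroxy-4-[(1R,3E,7E,11E)-1-hydroxy-4-(hydroxymethyl)-8,12,16-trimethylheptadeca-3,7,11,15-tetraen-1-yl]furan-2(5H)-one (both C5 epimers) | CC(C)=CCC/C(C)=C/CC/C(C)=C/CC/C(=C\C[C@@H](O)C1=CC(=O)OC1O)CO | intermediate
13 | hippolide C, 4-[(1R,3E,7E,11E)-1-hydroxy-4-(hydroxymethyl)-8,12,16-trimethylheptadeca-3,7,11,15-tetraen-1-yl]furan-2(5H)-one | CC(C)=CCC/C(C)=C/CC/C(C)=C/CC/C(=C\C[C@@H](O)C1=CC(=O)OC1)CO | target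

**Total step count:** 7. **Longest linear sequence:** 7 (steps 1 to 7).

**Steps most likely to fail**

Step 5. The long α-substituent on the dienol ether may slow γ-attack, allow some α-attack, or erode the facial discrimination of the catalyst. The fallback sets out from 8 and 9 and moves stereocontrol from the bond-forming event to a reagent-controlled ketone reduction. An achiral vinylogous Mukaiyama aldol reaction (BF3·OEt2, CH2Cl2, −78 °C) should give the racemic hydroxy ester F1. Buffered Dess–Martin oxidation (NaHCO3, CH2Cl2, 0 °C, product used without chromatography to avoid alkene migration) should give the 3-furyl ketone F2. Reduction with (S)-Me-CBS catalyst and catecholborane in toluene at −78 °C (furyl as the large group, CH2 as the small one) should return the (R)-alcohol, and the sequence comes back to the route at 10.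

Step 7. Singlet oxygen may attack the four trisubstituted alkenes in ene fashion during the irradiation, and the base-induced opening of the endoperoxide may lose regiocontrol. The fallback sets out from 9 and replaces base-directed opening by a silyl-directed one. α-Amino alkoxide-directed lithiation at C5 (lithium morpholide, then s-BuLi, then TMSCl, THF, −78 °C) should give 5-(trimethylsilyl)furan-3-carbaldehyde F3. Carried through the conditions of steps 5 and 6 with 8, this should give the silylfuryl hydroxy ester F4 and then the silylfuryl diol F5. The 2-silylfuran should react faster with singlet oxygen (Rose Bengal, O2, hν, −78 °C, no base), and the endoperoxide should collapse by 1,2-shift of silicon from carbon to peroxide oxygen, so that the silicon-bearing carbon becomes the lactone carbonyl. The sequence comes back to the route at 12, which is reduced as in step 7.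

Step 3. The homoallylic alkyl–palladium intermediate may undergo β-hydride elimination or protodeboronation, and the α-bromoenoate may decompose under the basic coupling conditions. The fallback sets out from 6 and replaces the cross-coupling by an enolate alkylation. Oxidation (NaOH, H2O2) should give (3E,7E)-homofarnesol F6, and iodination (I2, PPh3, imidazole) should give homofarnesyl iodide F7. Deconjugative α-alkylation of the lithium dienolate of methyl crotonate (LDA, THF/HMPA, −78 °C) with F7 should give the racemic β,γ-unsaturated ester F8. α-Deprotonation and O-silylation of F8 under the conditions of step 4 give the same dienol ether, and the sequence comes back to the route at 8.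

**Further compounds**
F1 | step 5 | racemic methyl (2E)-5-(furan-3-yl)-5-hydroxy-2-[(3E,7E)-4,8,12-trimethyltrideca-3,7,11-trien-1-yl]pent-2-enoate | CC(C)=CCC/C(C)=C/CC/C(C)=C/CC/C(=C\CC(O)c1ccoc1)C(=O)OC
F2 | step 5 | methyl (2E)-5-(furan-3-yl)-5-oxo-2-[(3E,7E)-4,8,12-trimethyltrideca-3,7,11-trien-1-yl]pent-2-enoate | CC(C)=CCC/C(C)=C/CC/C(C)=C/CC/C(=C\CC(=O)c1ccoc1)C(=O)OC
F3 | step 7 | 5-(trimethylsilyl)furan-3-carbaldehyde | O=Cc1coc([Si](C)(C)C)c1
F4 | step 7 | methyl (2E,5R)-5-hydroxy-5-[5-(trimethylsilyl)furan-3-yl]-2-[(3E,7E)-4,8,12-trimethyltrideca-3,7,11-trien-1-yl]pent-2-enoate | CC(C)=CCC/C(C)=C/CC/C(C)=C/CC/C(=C\C[C@@H](O)c1coc([Si](C)(C)C)c1)C(=O)OC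
F5 | step 7 | (1R,3E,7E,11E)-4-(hydroxymethyl)-8,12,16-trimethyl-1-[5-(trimethylsilyl)furan-3-yl]heptadeca-3,7,11,15-tetraen-1-ol | CC(C)=CCC/C(C)=C/CC/C(C)=C/CC/C(=C\C[C@@H](O)c1coc([Si](C)(C)C)c1)CO
F6 | step 3 | (3E,7E)-4,8,12-trimethyltrideca-3,7,11-trien-1-ol (homofarnesol) | CC(C)=CCC/C(C)=C/CC/C(C)=C/CCO
F7 | step 3 | (3E,7E)-1-iodo-4,8,12-trimethyltrideca-3,7,11-triene (homofarnesyl iodide) | CC(C)=CCC/C(C)=C/CC/C(C)=C/CCI
F8 | step 3 | racemic methyl (5E,9E)-2-ethenyl-6,10,14-trimethylpentadeca-5,9,13-trienoate | CC(C)=CCC/C(C)=C/CC/C(C)=C/CCC(C=C)C(=O)OC
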